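[catalyst] held still in Thursday's run: the starting material fell at 0.0794 h⁻¹ over the first 2.50 h and at 0.0785 h⁻¹ on average over the whole 12.0 h. So I froze [catalyst] and treated the loss as pseudo-first-order.

in all of them: starting material 0.10 M

|  | catalyst | temperature | remark | time |
|---|---|---|---|---|
| Monday's | 36 µM | 110 °C | run made earlier |  |
| Thursday's | 55 µM | 132 °C | run made earlier |  |
| south-east | 73 µM | 100 °C |  | 50 h |
| south-west | 73 µM | 120 °C |  | 50 h |
| west | 73 µM | 140 °C |  | 50 h |

| run | time / h | target / % | starting material / % |
|---|---|---|---|
| Monday's | 8.00 | 14 | 84 |
| Monday's | 15.0 | 24 | 73 |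
| Monday's | 25.0 | 38 | 61 |
| Monday's | 30.0 | 45 | 55 |
| Monday's | 40.0 | 53 | 44 |
| Thursday's | 2.50 | 18 | 82 |
| Thursday's | 5.00 | 32 | 71 |
| Thursday's | 8.00 | 45 | 54 |
| Thursday's | 10.0 | 50 | 47 |
| Thursday's | 12.0 | 57 | 39 |

(each reading ± 1.5 percentage points)

- the flask that comes out highest in amount of target, in percent of the starting material charged, or "all alike" when all lie within 1.5 percentage points (south-east / south-west / west / all alike)
- target at the end, in percent of the starting material charged, south-east
- target at the end, in percent of the starting material charged, south-west
- target at the end, in percent of the starting material charged, west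



West's charge and time gave 13.1 M·s of [catalyst] multiplied by time, the dose, and with [catalyst] frozen I let a flask's progress go by dose, at one temperature and one charge of starting material. Thursday's last reading stood at a dose of 2.38 M·s with 39% of the starting material left. West takes 5.50 times that dose, so even at Thursday's pace I reckoned 0.548% left at the end of west. Per unit of dose, Thursday's hotter run lost more starting material than Monday's, and west is hotter than Thursday's run. Thursday's target and starting material at its last time summed to 96.0%, which I read as a small leak from target. So in west I would have added neither [catalyst] nor time, since by this reckoning extra dose finds hardly any starting material.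

The forecast gave 72% for south-east, 84% for south-west and 60% for west, with south-west highest, on the ground of “slow target loss”.

The flasks gave 67.2%, 79.1% and 68.7% in that order, with south-west highest.

    target + catalyst ⇌ isomer of the product + catalyst, rate k1*[catalyst]*[target] forward; the back reaction follows from the equilibrium constant (K = 2.20, k = 26.0 M⁻¹ h⁻¹, Ea = 68.0 kJ mol⁻¹, ΔH = −41.0 kJ mol⁻¹)
    starting material + catalyst → catalyst + target (k = 340 M⁻¹ h⁻¹, Ea = 55.0 kJ mol⁻¹)
    (constants at 100 °C)

At the end of west, target was made at 0.0498 of the rate at which it was used up. West had reached a dose of 6.57 M·s at 25.0 h with 77.5% target, and at the full 13.1 M·s it held less, 68.7%.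

A second flask, like west but with 4.4 × 10⁻⁵ M of catalyst, takes a dose of 7.92 M·s, which lies between those two, so from west's 3.17% at 25.0 h I reckoned 1.56% of starting material left. It gave 1.56%, with 75.7% target, between west's two values.

(The runs come from a simulation with constants of no real substance; scatter was added.)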